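**Retrosynthetic overview**
- Target 18 comes from ethyl salicylate 17 by saponification; 17 comes from cyclohexenone 15 by bromination/dehydrobromination (aromatisation).
- Key disconnection: 15 is split into ethyl acetoacetate 12 and enal 11 by an intermolecular Michael addition, followed by intramolecular aldol condensation. This is the only ring formed; the phenyl ring is bought intact.
- Enal 11 comes from aldehyde 7 by HWE olefination, DIBAL-H reduction and MnO2 oxidation.
- Aldehyde 7 comes from alcohol 6, whose chain is assembled by Cu-catalysed coupling of phenethylmagnesium chloride 4 with THP-protected 11-bromoundecanol 3.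

Assumption: the target has no stereocentre, so no enantiocontrol is needed; the transient stereocentres in 3, 5 and 13–16 are carried as racemic/diastereomeric mixtures and vanish before the target.

**Step 1**
Reactants: 1 11-bromoundecan-1-ol; 2 3,4-dihydro-2H-pyran
Product: 3 2-[(11-bromoundecyl)oxy]tetrahydro-2H-pyran (racemic acetal)
Conditions: DHP (1.3 equiv), PPTS (5 mol %), CH2Cl2, rt
Reagents that add atoms: 3,4-dihydro-2H-pyran (2), C1=COCCC1
Why: Acid-catalysed addition of the alcohol to the enol ether (THP protection) masks the OH before the Grignard step.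

**Step 2**
Reactants: 3 2-[(11-bromoundecyl)oxy]tetrahydro-2H-pyran; 4 phenethylmagnesium chloride (commercial THF solution)
Product: 5 2-[(13-phenyltridecyl)oxy]tetrahydro-2H-pyran
Conditions: 4 (1.4 equiv), Li2CuCl4 (3 mol %), THF, −10 °C → rt
Reagents that add atoms: phenethylmagnesium chloride (4), Cl[Mg]CCc1ccccc1
Why: Kochi-type copper-catalysed sp3–sp3 cross-coupling of a primary Grignard reagent with a primary alkyl bromide; the THP ether is inert.

**Step 3**
Reactants: 5 2-[(13-phenyltridecyl)oxy]tetrahydro-2H-pyran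
Product: 6 13-phenyltridecan-1-ol
Conditions: p-TsOH·H2O (5 mol %), MeOH, rt
Reagents that add atoms: none
Why: Acid-catalysed transacetalisation to methanol releases the primary alcohol; nothing else in the molecule is acid-labile.

**Step 4**
Reactants: 6 13-phenyltridecan-1-ol
Product: 7 13-phenyltridecanal
Conditions: TEMPO (10 mol %), PhI(OAc)2 (1.1 equiv), CH2Cl2, rt
Reagents that add atoms: none
Why: TEMPO/BAIB (oxoammonium) oxidation stops cleanly at the aldehyde for unhindered primary alcohols.

**Step 5**
Reactants: 7 13-phenyltridecanal; 8 triethyl phosphonoacetate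
Product: 9 ethyl (E)-15-phenylpentadec-2-enoate
Conditions: 8 (1.15 equiv), NaH (1.1 equiv), THF, 0 °C → rt
Reagents that add atoms: triethyl phosphonoacetate (8), CCOC(=O)CP(=O)(OCC)OCC
Why: Horner–Wadsworth–Emmons olefination of an aliphatic aldehyde with a stabilised phosphonate gives the E-enoate reliably.

**Step 6**
Reactants: 9 ethyl (E)-15-phenylpentadec-2-enoate
Product: 10 (E)-15-phenylpentadec-2-en-1-ol
Conditions: DIBAL-H (2.3 equiv), CH2Cl2, −78 → 0 °C; Rochelle salt work-up
Reagents that add atoms: none
Why: DIBAL-H reduces the enoate 1,2-selectively to the allylic alcohol without touching the C=C.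

**Step 7**
Reactants: 10 (E)-15-phenylpentadec-2-en-1-ol
Product: 11 (E)-15-phenylpentadec-2-enal
Conditions: activated MnO2 (15 equiv), CH2Cl2, rt
Reagents that add atoms: none
Why: MnO2 oxidises allylic alcohols chemoselectively to enals without over-oxidation or loss of alkene geometry.

**Step 8 (key step)**
Reactants: 11 (E)-15-phenylpentadec-2-enal; 12 ethyl acetoacetate
Product: 15 ethyl 2-oxo-6-(12-phenyldodecyl)cyclohex-3-ene-1-carboxylate (diastereomer mixture, racemic), via ethyl 2-acetyl-5-oxo-3-(12-phenyldodecyl)pentanoate 13 (not isolated), via ethyl 4-hydroxy-2-oxo-6-(12-phenyldodecyl)cyclohexane-1-carboxylate 14 (not isolated)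
Conditions: 12 (1.1 equiv), NaOEt (0.15 equiv), EtOH, −5 °C (slow addition of 11) → rt, 16 h; then p-TsOH·H2O (0.1 equiv), toluene, reflux (Dean–Stark), 1 h
Reagents that add atoms: ethyl acetoacetate (12), CCOC(=O)CC(C)=O
Why: Intermolecular Michael addition of the acetoacetate enolate to the enal β-carbon gives 13, whose methyl ketone closes on the aldehyde (intramolecular aldol) to 14; dehydration gives the conjugated cyclohexenone (Robinson-type annulation). The new stereocentres are not controlled because they are destroyed in step 9.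

**Step 9**
Reactants: 15 ethyl 2-oxo-6-(12-phenyldodecyl)cyclohex-3-ene-1-carboxylate
Product: 17 ethyl 2-hydroxy-6-(12-phenyldodecyl)benzoate, via ethyl 1-bromo-2-oxo-6-(12-phenyldodecyl)cyclohex-3-ene-1-carboxylate 16 (not isolated)
Conditions: Br2 (1.0 equiv), AcOH, 15 °C, dark; then 90 °C, 3 h
Reagents that add atoms: none
Why: The β-keto ester enol is brominated at C1 far faster than the unactivated phenyl ring; thermal loss of HBr gives a cyclohexadienone that tautomerises to the salicylate (bromination–dehydrobromination aromatisation).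

**Step 10**
Reactants: 17 ethyl 2-hydroxy-6-(12-phenyldodecyl)benzoate
Product: 18 2-hydroxy-6-(12-phenyldodecyl)benzoic acid
Conditions: KOH (10 equiv), DMSO/H2O (4:1), 90 °C; then cold 2 M HCl to pH 2, 0 °C
Reagents that add atoms: potassium hydroxide, [K+].[OH-]
Why: Forcing saponification in a dipolar aprotic medium overcomes the 2,6-disubstitution; the product stays as the stable dianion until cold acidification, which avoids decarboxylation.

**Compound list**
1 | 11-bromoundecan-1-ol | OCCCCCCCCCCCBr | starting material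
2 | 3,4-dihydro-2H-pyran | C1=COCCC1 | starting material
3 | 2-[(11-bromoundecyl)oxy]tetrahydro-2H-pyran (racemic) | BrCCCCCCCCCCCOC1CCCCO1 | intermediate
4 | phenethylmagnesium chloride | Cl[Mg]CCc1ccccc1 | starting material
5 | 2-[(13-phenyltridecyl)oxy]tetrahydro-2H-pyran (racemic) | c1ccccc1CCCCCCCCCCCCCOC1CCCCO1 | intermediate
6 | 13-phenyltridecan-1-ol | OCCCCCCCCCCCCCc1ccccc1 | intermediate
7 | 13-phenyltridecanal | O=CCCCCCCCCCCCCc1ccccc1 | intermediate
8 | triethyl phosphonoacetate | CCOC(=O)CP(=O)(OCC)OCC | starting material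
9 | ethyl (E)-15-phenylpentadec-2-enoate | CCOC(=O)/C=C/CCCCCCCCCCCCc1ccccc1 | intermediate
10 | (E)-15-phenylpentadec-2-en-1-ol | OC/C=C/CCCCCCCCCCCCc1ccccc1 | intermediate
11 | (E)-15-phenylpentadec-2-enal | O=C/C=C/CCCCCCCCCCCCc1ccccc1 | intermediate
12 | ethyl acetoacetate | CCOC(=O)CC(C)=O | starting material
13 | ethyl 2-acetyl-5-oxo-3-(12-phenyldodecyl)pentanoate (stereoisomer mixture) | CCOC(=O)C(C(C)=O)C(CC=O)CCCCCCCCCCCCc1ccccc1 | intermediate (not isolated)
14 | ethyl 4-hydroxy-2-oxo-6-(12-phenyldodecyl)cyclohexane-1-carboxylate (stereoisomer mixture) | CCOC(=O)C1C(=O)CC(O)CC1CCCCCCCCCCCCc1ccccc1 | intermediate (not isolated)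
15 | ethyl 2-oxo-6-(12-phenyldodecyl)cyclohex-3-ene-1-carboxylate (stereoisomer mixture) | CCOC(=O)C1C(=O)C=CCC1CCCCCCCCCCCCc1ccccc1 | intermediate
16 | ethyl 1-bromo-2-oxo-6-(12-phenyldodecyl)cyclohex-3-ene-1-carboxylate (stereoisomer mixture) | CCOC(=O)C1(Br)C(=O)C=CCC1CCCCCCCCCCCCc1ccccc1 | intermediate (not isolated)
17 | ethyl 2-hydroxy-6-(12-phenyldodecyl)benzoate | CCOC(=O)c1c(O)cccc1CCCCCCCCCCCCc1ccccc1 | intermediate
18 | 2-hydroxy-6-(12-phenyldodecyl)benzoic acid | O=C(O)c1c(O)cccc1CCCCCCCCCCCCc1ccccc1 | target

**Totals**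
Total step count: 10. Longest linear sequence: 10 steps (1 → 18).

**Steps most likely to fail, with fallbacks**

Step 8 (Michael/aldol annulation; risk of 1,2-addition or enal oligomerisation under alkoxide). The fallback sets out from aldehyde 7 (with 12) and comes back at keto-aldehyde 13. Lehnert–Knoevenagel condensation of 7 with ethyl acetoacetate 12 (TiCl4, pyridine, THF, 0 °C) gives ethyl 2-acetyl-15-phenylpentadec-2-enoate F1 as an E/Z mixture. Hosomi–Sakurai conjugate allylation (allyltrimethylsilane, TiCl4, CH2Cl2, −78 °C) converts it into ethyl 2-acetyl-3-(12-phenyldodecyl)hex-5-enoate F2. Lemieux–Johnson cleavage of the terminal alkene (cat. OsO4, NaIO4, 2,6-lutidine, dioxane/H2O) then delivers 13, which is cyclised and dehydrated to 15 with the base/acid sequence of step 8.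

Step 9 (aromatisation; risk of over-bromination or incomplete HBr loss). The fallback sets out from 15 and comes back at 17. The sodium enolate of 15 (NaH, THF, 0 °C) is selenenylated with PhSeCl to give ethyl 2-oxo-6-(12-phenyldodecyl)-1-(phenylselanyl)cyclohex-3-ene-1-carboxylate F3. Oxidation with 30 % H2O2 (CH2Cl2, pyridine, 0 °C → rt) gives the selenoxide ethyl 2-oxo-6-(12-phenyldodecyl)-1-(phenylseleninyl)cyclohex-3-ene-1-carboxylate F4. This undergoes syn-elimination towards C6–H, and the dienone tautomerises to 17, with no electrophilic halogen present.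

Step 10 (saponification of the hindered, chelated 2,6-disubstituted ester). The fallback sets out from 17 and comes back at 18. It uses non-hydrolytic alkyl–oxygen cleavage: iodotrimethylsilane generated in situ (TMSCl/NaI, MeCN, reflux) dealkylates the ethyl ester by SN2 attack of iodide at the ethyl group, giving trimethylsilyl 2-hydroxy-6-(12-phenyldodecyl)benzoate F5. Mild aqueous work-up hydrolyses the silyl ester to 18.

**Further compounds**
F1 | step 8 | ethyl 2-acetyl-15-phenylpentadec-2-enoate (E/Z mixture) | CCOC(=O)C(C(C)=O)=CCCCCCCCCCCCCc1ccccc1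
F2 | step 8 | ethyl 2-acetyl-3-(12-phenyldodecyl)hex-5-enoate (stereoisomer mixture) | CCOC(=O)C(C(C)=O)C(CC=C)CCCCCCCCCCCCc1ccccc1
F3 | step 9 | ethyl 2-oxo-6-(12-phenyldodecyl)-1-(phenylselanyl)cyclohex-3-ene-1-carboxylate (stereoisomer mixture) | CCOC(=O)C1([Se]c2ccccc2)C(=O)C=CCC1CCCCCCCCCCCCc1ccccc1
F4 | step 9 | ethyl 2-oxo-6-(12-phenyldodecyl)-1-(phenylseleninyl)cyclohex-3-ene-1-carboxylate (stereoisomer mixture) | CCOC(=O)C1([Se](=O)c2ccccc2)C(=O)C=CCC1CCCCCCCCCCCCc1ccccc1
F5 | step 10 | trimethylsilyl 2-hydroxy-6-(12-phenyldodecyl)benzoate | C[Si](C)(C)OC(=O)c1c(O)cccc1CCCCCCCCCCCCc1ccccc1
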